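How much of the charge can still stand as target at 15 min in the alder flask, which has been followed for 3.00 min?

| flask | solid substrate | solid reagent | remark | time |
|---|---|---|---|---|
| alder | 2 M | 2.4 M | the very flask that is asked about, followed so far |  |
| flask | 2.0 M | 2.40 M |  | 15 min |
alder run (percent of the solid substrate charged)

| time / min | target / % | dissolved substrate / % |
|---|---|---|
| 0.833 | 2.9 | 22.7 |
| 1.50 | 8.5 | 32.5 |
| 2.50 | 17.6 | 41.0 |
| 3.00 | 22.1 | 44.9 |

(standard deviation of a reading: 0.3 percentage points)
- spring: doubling the solubility of the solid substrate, all else as stated
- summer: doubling the solubility of the solid reagent, all else as stated
- dawn: doubling the dissolution coefficient of the solid substrate, all else as stated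
- midnight: doubling the dissolution coefficient of the solid reagent, all else as stated
- as a solid, counted per litre of solution: solid substrate, solid reagent
- at the start none of the solid substrate is in solution
- at the start none of the solid reagent is in solution
- dissolved substrate means what is dissolved; the solid is not counted in it
* target at 15 min, in percent of the solid substrate charged
* concentration of dissolved substrate in solution at 4.0 min, in percent of saturation
* the change that raises the amount of target at 15 min, in percent of the solid substrate charged most ("none" if none brings more than 2 percentage points) (spring / summer / dawn / midnight / none)
* amount of target at 15 min, in percent of the solid substrate charged, after midnight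

I draw the curve from the alder readings. Target plus dissolved substrate is what has left the solid. That sum rises at 0.273 min⁻¹ up to 1.50 min and at 0.173 min⁻¹ after it, and I replace dissolved substrate in each stretch by its mean, 16.2% and 38.7%. The two stretches give a dissolution coefficient of 0.445 min⁻¹ and a saturation level of 77.6% of the charge, which leaves 22.4%. I call this the headroom, the part of the charge that a saturated solution can't hold as dissolved substrate; it has to stand as target or as solid.

Target climbs at a flat 0.0907 min⁻¹, so dissolved substrate reaches 49.3% at 4.0 min, or 63.5% of saturation. The knee comes near 5.55 min, where target plus dissolved substrate reach the whole charge.

But the flat slope hides a fall. Target's slope per dissolved substrate, a pseudo-first-order coefficient, drops from 0.304 min⁻¹ to 0.234 min⁻¹, a reading that halves in about 2.88 min, which is shorter than the 15 min asked about. I read this as the step to target running back as target builds up, and I assume that the partner, the reagent in solution, fades later on. Dissolved substrate then climbs to its level and target sinks towards the headroom. I commit to about 22.4% for target, the same after midnight, and none as the best change.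

The forecast says 98% (range 93% to 99.8%), 62% of saturation, none as best change and 99.8% after midnight, holding that “the tail finishes by 15 min”.

The flask gives 22.8%, 66.6% of saturation, none as best change and 21.8% after midnight.

    solid substrate ⇌ dissolved substrate, rate k1*(cs1 - [dissolved substrate]) while solid is left; crystals form when [dissolved substrate] > cs1 (solubility = 1.50 M, k = 0.00810 s⁻¹)
    dissolved substrate + partner ⇌ target (K = 0.900 M⁻¹, k = 0.00740 M⁻¹ s⁻¹)
    partner → side product (k = 0.00300 s⁻¹)
    solid reagent ⇌ partner, rate k4*(cs4 - [partner]) while solid is left; crystals form when [partner] > cs4 (solubility = 1.20 M, k = 0.0290 s⁻¹)

At 15.0 min the alder flask holds 76.6% as dissolved substrate, and target with solid substrate stands at 23.4%, beside my headroom of 22.4%. The same reckoning on the neighbouring flask, charged with 1.4 M of solid reagent and otherwise unchanged, keeps the headroom at 22.4%, so less target should mean more solid. That flask ends with 12.3% target and 10.8% solid substrate, together 23.1%, with dissolved substrate at 76.8%.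

The runs stem from a simulated flask from invented constants; scatter was added.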